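## Analysis of the target

The target is a trans-fused decalin that carries a 2-methyl-1,4-benzoquinone through a CH2 group on a quaternary ring carbon. With the locants used below (ring A: C-1 to C-5 and C-10; ring B: C-5 to C-10), ring B holds the angular quaternary C-5 (CH3), C-8 (CH–CH3) and the quaternary C-9 (CH3 and CH2Ar). Ring A holds an exocyclic isopropylidene at C-3 and a 2-carboxyethyl chain at C-4. There are five stereocentres (C-4, C-5, C-8, C-9, C-10). The three ring-B methyls and the C-4 chain lie on one face (β); H-10, H-8, H-4 and the arylmethyl group lie on the other. The C-5 and C-9 methyls are 1,3-diaxial across the ring-fusion CH. The sensitive groups are the quinone (base, nucleophiles, reductants), carried as its dimethyl ether to the last step, the tetrasubstituted isopropylidene (acid-induced migration would erase C-4), and the acid. The hard part is C-9: a reagent reaching a C-9/C-10 π system from outside takes the α face, away from the angular methyl, so with the large arylmethyl group already on C-9 the small methyl must go onto the hindered β face. The strategy rests on the fact that this methyl carbon is one bond from C-10, which ends as a CH. It can be held for a while on both C-9 and C-10 as the CH2 of a cyclopropane, delivered to the β face by a hydroxyl on C-1, and the C-10–CH2 bond can then be cut again.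

## Retrosynthetic reasoning

**Quinone.** 36 is traced to the hydroquinone dimethyl ether 35 by cutting the two O–CH3 bonds. The quinone would not survive the enolate, organometallic and reductive steps, so the forward oxidation has to be the last step and must spare the tetrasubstituted alkene.

**Isopropylidene.** 35 comes from ester 34, and the C-3=C(CH3)2 bond is cut back to ketone 32 through dibromoalkene 33. The alkene is made late and without acid because it is strained against the equatorial C-4 chain and could migrate into the ring. In 32 the C-4 hydrogen is α to the carbonyl, and the wanted equatorial chain is the more stable arrangement.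

**C-3 oxygen and C-4 hydrogen.** 32 is traced to alkene 29 by removing O from C-3 and H from C-4. A syn hydroboration from the face opposite the angular methyl gives both, and fixes C-4.

**Acid chain.** The C-4–CH2 bond of 29 is cut to enol triflate 28 and the zinc homoenolate 4. Ketone 27 can enolise only toward C-3, so a single triflate forms. The whole sequence is a 1,2-carbonyl transposition with chain attachment.

**C-1 oxygen and ketal.** 27 is traced to ketone 23 by putting back the C-1 carbonyl (through alkene 25 and enol triflate 24) and the C-4 ketal. The forward route must remove the C-1 oxygen without enolising toward C-10.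

**C-10–CH2 bond.** 23 is traced to cyclopropyl ketone 21 by re-forming the C-10–CH2 bond, and 21 to carbinol 20. The forward opening must cut only that bond and protonate C-10 from the α face.

**Key disconnection.** 20 is cut at C-9–CH2 and C-10–CH2 to allylic alcohol 18 and a methylene carbenoid. This is the only point where the C-9 methyl can reach the β face: the C-1 hydroxyl sits on that face next to the alkene and carries the reagent there.

**C-8 methyl and C-1 hydroxyl.** 18 is traced through silyl ether 17, diene 16 and dienyl triflate 15 to hydroxy enone 13 (as its ether 14), and 13 to enone ketal 11. The enone carbonyl serves twice: its dienol ether admits oxygen at C-1, and its enol triflate exchanges the carbonyl for methyl. Hydrogenating the C-7=C-8 bond rather than an exocyclic methylene puts the face choice under control of the angular methyl, which is syn-axial to C-7.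

**Decalin.** 11 comes from enedione 10, and 10 from triketone 9 by cutting the C-9=C-10 bond (aldol condensation) and the C-5–C-6 bond (Michael addition) to dione 8 and vinyl ketone 7. The arylmethyl group thus arrives with the annulation.

**Vinyl ketone.** 7 is cut at the acyl–vinyl bond to ester 5, 5 at the aryl–CH2 bond to bromide 3 and zinc reagent 4, and 3 goes back to phenol 1, whose hydroxyl fixes the position of the bromine.

## Alternatives that were turned down

**Alternative 1:** benzannulation of the quinone ring. The arene is cut at three C–C bonds into a terminal alkyne on the benzylic CH2 (A2), a propenyl methoxycarbene complex of Cr(CO)5 (A3) and CO. Heating A2 with A3 should give the 4-methoxyphenol A1 by alkyne insertion, CO insertion and electrocyclisation, and one oxidation then gives the quinone.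
- For: it is convergent; the arene substitution pattern follows from the insertion rule (large alkyne substituent next to the phenol); no electron-rich arene is carried through reductions; and the quaternary C-9 could be made by propargylation of a methyl-bearing enolate from the open α face. On these points it is as strong as or stronger than the chosen route.
- Against: it leaves the decalin problem untouched, since the whole ring system with all five stereocentres and the C-3/C-4 array must be finished first. A stoichiometric chromium reaction is then run on the most advanced intermediate.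
- The chosen route offers in its place an arene bought as a cheap phenol, no stoichiometric chromium, and the arylmethyl group installed by the annulation itself.

**Alternative 2:** intramolecular Diels–Alder reaction of a vinylallene. The C-5–C-10 and C-3–C-4 bonds are cut to the acyclic enal A5. Heat or a Lewis acid should close ring A by cycloaddition and ring B through the tether, giving aldehyde A4.
- For: two rings, three stereocentres and the isopropylidene come from one step. On bond economy in the key step it is stronger.
- Against: A5 needs the vicinal C-8/C-9 centres, one quaternary, set in an open chain, which is harder than in a ring. The dienophile is trisubstituted and must form a quaternary carbon beside a quaternary tether carbon, so the reaction should be slow. Endo/exo and facial control with such a tether cannot be predicted with confidence. A4 still needs a two-carbon chain extension and saturation of a disubstituted alkene that is conjugated with the isopropylidene.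
- The chosen route offers stereocontrol by ring-bound elements (angular methyl, tethered hydroxyl) at every centre.

**Alternative 3:** epoxide-initiated polyene bicyclisation. The C-9–C-10 and C-4–C-5 bonds are cut to the epoxy diene silyl enol ether A7. MeAlCl2 should open the epoxide at the arylmethyl-bearing carbon, and the alkene and the enol ether then close rings B and A to give hydroxy ketone A6.
- For: both rings, the trans fusion, four stereocentres and the acid chain come from one step, and the C-3 ketone is in place for the isopropylidene. In bonds formed per step it is the strongest of the four.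
- Against: the initiating tertiary cation sits one CH2 from a very electron-rich arene, so Friedel–Crafts capture and hydride or methyl shifts compete with the first ring closure. C-8 ends as a carbinol, not a methyl carbon, so oxidation, methylenation and a face-selective hydrogenation must follow. The trisubstituted epoxide and two defined alkene geometries must be built first.
- The chosen route offers ionic steps that never place a cation near the arene, and a C-8 methyl set before the key step.

Key step: step 14

Conventions and assumptions:
- Locants: ring A = C-1, C-2, C-3, C-4, C-5, C-10; ring B = C-5 to C-10; C-5 bears the angular methyl, C-10 is the ring-fusion CH, C-9 bears the arylmethyl group, C-8 the secondary methyl, C-4 (next to C-5) the acid chain, C-3 the isopropylidene. β is the face of the C-5 methyl. Ar = 2,5-dimethoxy-3-methylphenyl.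
- Remark: (3-ethoxy-3-oxopropyl)zinc bromide (4) is taken as a purchased THF solution.

## Route

Step 1
Reactants: 1 4-methoxy-2-methylphenol
Product: 2 2-bromo-4-methoxy-6-methylphenol
Conditions: NBS, i-Pr2NH (cat.), CH2Cl2, 0 °C
Reagents that add atoms: N-bromosuccinimide, O=C1CCC(=O)N1Br
Why: Electrophilic aromatic bromination (amine-mediated ortho-bromination of phenols); the hydroxyl is the strongest director, its para position is blocked by OMe and one ortho position by CH3, so bromine should enter the free ortho carbon.

Step 2
Reactants: 2 2-bromo-4-methoxy-6-methylphenol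
Product: 3 1-bromo-2,5-dimethoxy-3-methylbenzene
Conditions: MeI, K2CO3, acetone, reflux
Reagents that add atoms: iodomethane, CI
Why: Williamson ether synthesis on a phenoxide; it gives the hydroquinone dimethyl ether that masks the quinone to the end.

Step 3
Reactants: 3 1-bromo-2,5-dimethoxy-3-methylbenzene; 4 (3-ethoxy-3-oxopropyl)zinc bromide
Product: 5 ethyl 3-(2,5-dimethoxy-3-methylphenyl)propanoate
Conditions: Pd(OAc)2 (2 mol %), SPhos (4 mol %), THF, 50 °C
Reagents that add atoms: none
Why: Negishi coupling of an aryl bromide with a primary alkylzinc halide; the biaryl phosphine tolerates the ortho methoxy group and suppresses β-hydride elimination, and the ester is inert to the zinc reagent.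

Step 4
Reactants: 5 ethyl 3-(2,5-dimethoxy-3-methylphenyl)propanoate
Product: 7 5-(2,5-dimethoxy-3-methylphenyl)pent-1-en-3-one, via Weinreb amide 6 (not isolated)
Conditions: MeNH(OMe)·HCl, i-PrMgCl, THF, −20 °C; then CH2=CHMgBr, −20 → 0 °C; poured into cold 1 M HCl
Reagents that add atoms: vinylmagnesium bromide, C=C[Mg]Br; N,O-dimethylhydroxylamine hydrochloride, CNOC.Cl (atoms kept only in 6)
Why: Weinreb ketone synthesis run in one flask; the magnesium amide converts the ester into 6, whose chelated adduct with the vinyl Grignard reagent releases the vinyl ketone only on the acidic inverse quench, which also limits conjugate addition of the liberated amine.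

Step 5
Reactants: 7 5-(2,5-dimethoxy-3-methylphenyl)pent-1-en-3-one; 8 2-methylcyclohexane-1,3-dione
Product: 9 2-[5-(2,5-dimethoxy-3-methylphenyl)-3-oxopentyl]-2-methylcyclohexane-1,3-dione
Conditions: Et3N (10 mol %), MeCN, rt
Reagents that add atoms: none
Why: Michael addition of the stabilised dione enolate to the vinyl ketone, the first half of a Robinson annulation; it forms the quaternary carbon that becomes C-5.

Step 6
Reactants: 9 triketone
Product: 10 (5R)-9-(ArCH2)-5-methyl-Δ9(10)-octalin-4,8-dione
Conditions: D-phenylalanine (1.0 equiv), (1S)-(+)-10-camphorsulfonic acid (0.5 equiv), DMF, 30 → 70 °C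
Reagents that add atoms: none
Why: Amino-acid-mediated intramolecular aldol condensation of Hajos–Parrish type; the enamine of the side-chain ketone attacks one of the two enantiotopic ring carbonyls under direction of the carboxylic acid, and a primary amino acid is used because the enamine carbon is substituted. The D-amino acid should give the (5R) enone, the mirror image of the series obtained with L-amino acids, and this single centre controls all later ones.

Step 7
Reactants: 10 enedione
Product: 11 (5R)-4,4-ethylenedioxy-9-(ArCH2)-5-methyl-Δ9(10)-octalin-8-one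
Conditions: HOCH2CH2OH, p-TsOH·H2O (cat.), 4 Å MS, rt
Reagents that add atoms: ethylene glycol, OCCO
Why: Chemoselective ketalisation; the saturated C-4 ketone is more electrophilic than the conjugated C-8 ketone, and at room temperature the C-9=C-10 bond should not move.

Step 8
Reactants: 11 enone ketal
Product: 13 4,4-ethylenedioxy-1β-hydroxy-9-(ArCH2)-5β-methyl-Δ9(10)-octalin-8-one, via silyl dienol ether 12 (not isolated)
Conditions: TBSOTf, Et3N, CH2Cl2, 0 °C; then mCPBA, NaHCO3, CH2Cl2, −20 → 0 °C
Reagents that add atoms: 3-chloroperoxybenzoic acid, OOC(=O)c1cccc(Cl)c1; tert-butyldimethylsilyl trifluoromethanesulfonate, CC(C)(C)[Si](C)(C)OS(=O)(=O)C(F)(F)F (atoms kept only in 12)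
Why: Vinylogous Rubottom oxidation; soft enolisation gives the extended 1(10),8-dienol ether and the peracid attacks its terminal carbon C-1. Axial attack on the face of the angular methyl is stereoelectronically preferred, as in the 6β-hydroxylation of steroidal dienol ethers, and an equatorial C-1 oxygen would suffer allylic 1,3-strain with the arylmethyl group on C-9, so the 1β (axial) alcohol should form.

Step 9
Reactants: 13 1β-hydroxy enone
Product: 14 1β-triethylsilyl ether of 13
Conditions: TESOTf, 2,6-lutidine, CH2Cl2, −78 → 0 °C
Reagents that add atoms: triethylsilyl trifluoromethanesulfonate, CC[Si](CC)(CC)OS(=O)(=O)C(F)(F)F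
Why: Silylation of a hindered axial alcohol with a silyl triflate; the ether prevents base-induced isomerisation of the γ-hydroxy enone to a 1,4-diketone and keeps the oxygen out of the next three steps.

Step 10
Reactants: 14 silyloxy enone
Product: 15 4,4-ethylenedioxy-1β-(triethylsilyloxy)-9-(ArCH2)-5β-methyl-8-(trifluoromethanesulfonyloxy)-octalin-7,9(10)-diene
Conditions: LiN(SiMe3)2, THF, −78 °C; PhNTf2, −78 → 0 °C
Reagents that add atoms: N-phenylbis(trifluoromethanesulfonimide), O=S(=O)(N(c1ccccc1)S(=O)(=O)C(F)(F)F)C(F)(F)F
Why: Kinetic deprotonation of an enone at the α′ carbon (C-7) gives the cross-conjugated dienolate, which is sulfonylated on oxygen; the C-9=C-10 bond stays in place.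

Step 11
Reactants: 15 dienyl triflate
Product: 16 4,4-ethylenedioxy-1β-(triethylsilyloxy)-9-(ArCH2)-5β,8-dimethyl-octalin-7,9(10)-diene
Conditions: MeMgBr, Fe(acac)3 (5 mol %), THF/NMP, −30 → 0 °C
Reagents that add atoms: methylmagnesium bromide, C[Mg]Br
Why: Iron-catalysed Kumada-type coupling of an alkenyl triflate with a methyl Grignard reagent; it replaces the former carbonyl oxygen by CH3 with the alkene positions fixed, and ketal, silyl ether and aryl ethers tolerate the conditions.

Step 12
Reactants: 16 homoannular diene
Product: 17 4,4-ethylenedioxy-1β-(triethylsilyloxy)-9-(ArCH2)-5β,8β-dimethyl-Δ9(10)-octalin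
Conditions: H2 (1 atm), RhCl(PPh3)3 (10 mol %), toluene/EtOH, rt
Reagents that add atoms: none
Why: 1,2-Hydrogenation of the less substituted double bond of a homoannular diene, as in the conversion of steroidal 5,7-dienes into 5α-7-enes; the tetrasubstituted C-9=C-10 bond is too hindered to bind the catalyst. The angular methyl is syn-axial to C-7, so both hydrogens should arrive from the α face and leave the C-8 methyl β.

Step 13
Reactants: 17 silyl ether
Product: 18 4,4-ethylenedioxy-9-(ArCH2)-5β,8β-dimethyl-Δ9(10)-octalin-1β-ol
Conditions: Bu4NF, THF, 0 °C → rt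
Reagents that add atoms: none
Why: Fluoride cleavage of the Si–O bond; acid is avoided because the allylic alcohol next to a tetrasubstituted alkene would ionise.

Step 14
Reactants: 18 allylic alcohol
Product: 20 4,4-ethylenedioxy-9α-(ArCH2)-5β,8β-dimethyl-9β,10β-methanodecalin-1β-ol, via ethylzinc alkoxide 19 (not isolated)
Conditions: Et2Zn, CH2I2, CH2Cl2, 0 °C → rt
Reagents that add atoms: diiodomethane, ICI; diethylzinc, CC[Zn]CC (atoms kept only in 19)
Why: Et2Zn converts the hydroxyl of 18 into the ethylzinc alkoxide 19, and Et2Zn with CH2I2 gives the iodomethylzinc carbenoid, which binds to the alkoxide oxygen and transfers CH2 to the C-9=C-10 bond in a concerted butterfly-type [2+1] addition; this is the hydroxyl-directed Simmons–Smith cyclopropanation of cyclic allylic alcohols, which is known for tetrasubstituted octalin alkenes. The three-membered ring closes in one step by syn addition of the methylene to both alkene carbons, so the C-9–CH2 and C-10–CH2 bonds form on the same face. Both new stereocentres, C-9 and C-10, are set by the C-1 alkoxide, which is β and pseudoaxial (an equatorial oxygen would clash with the arylmethyl group on C-9), so the C–O bond stands almost perpendicular to the alkene plane and the bound carbenoid can reach only the β face. The step needs addition on the face that carries the C-5 and C-8 methyls, which an untethered reagent avoids; the tether secures it because directed transfer should be much faster than undirected transfer to an unactivated tetrasubstituted alkene. The arene, the ketal and C-8 should not be touched, and an excess of carbenoid is used so that cyclopropanation outruns O-methylation of the alkoxide.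

Step 15
Reactants: 20 cyclopropyl carbinol
Product: 21 4,4-ethylenedioxy-9α-(ArCH2)-5β,8β-dimethyl-9β,10β-methanodecalin-1-one
Conditions: Dess–Martin periodinane, NaHCO3, CH2Cl2, rt
Reagents that add atoms: none
Why: Oxidation of a hindered secondary alcohol under buffered, non-acidic conditions; no cyclopropylcarbinyl cation can form, and the ketone now activates the two cyclopropane bonds at C-10.

Step 16
Reactants: 21 cyclopropyl ketone
Product: 23 4,4-ethylenedioxy-9α-(ArCH2)-5β,8β,9β-trimethyl-trans-decalin-1-one (10α-H), via lithium enolate 22 (not isolated)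
Conditions: Li, NH3 (l)/THF, −78 °C, 15 min; solid NH4Cl
Reagents that add atoms: lithium, [Li] (atoms kept only in 22)
Why: Dissolving-metal opening of a conjugated cyclopropyl ketone; electron transfer to the carbonyl cleaves a cyclopropane bond at C-10, and the departing carbon takes on carbanion character, so the primary CH2 should leave in preference to the tertiary C-9, which gives the 9β-methyl group and enolate 22. A dissolving metal is preferred to a radical-type reductant such as SmI2, which would favour the tertiary C-9 radical and ring enlargement. Enolate 22 is protonated at C-10 from the α face, away from the β methyls on C-5 and C-9, to give the trans ring fusion; no alcohol is added, so the aryl ring should not be reduced.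

Step 17
Reactants: 23 trans-decalin-1-one
Product: 24 4,4-ethylenedioxy-9α-(ArCH2)-5β,8β,9β-trimethyl-1-(trifluoromethanesulfonyloxy)-trans-octal-1-ene
Conditions: KN(SiMe3)2, THF, −78 °C; PhNTf2
Reagents that add atoms: N-phenylbis(trifluoromethanesulfonimide), O=S(=O)(N(c1ccccc1)S(=O)(=O)C(F)(F)F)C(F)(F)F
Why: Kinetic enol triflate formation; only the C-2 hydrogens are accessible, because H-10 is buried between two quaternary carbons, so the ring fusion set in step 16 is not exposed to equilibration.

Step 18
Reactants: 24 enol triflate
Product: 25 4,4-ethylenedioxy-9α-(ArCH2)-5β,8β,9β-trimethyl-trans-octal-1-ene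
Conditions: Pd(OAc)2 (5 mol %), PPh3, HCO2H, n-Bu3N, DMF, 60 °C
Reagents that add atoms: none
Why: Palladium-catalysed formate reduction of a vinyl triflate (oxidative addition to zerovalent palladium, formate-to-hydride exchange with loss of CO2, reductive elimination); it removes the C-1 oxygen without base or heat at C-10.

Step 19
Reactants: 25 alkene
Product: 27 9α-(ArCH2)-5β,8β,9β-trimethyl-trans-decalin-4-one, via saturated ketal 26 (not isolated)
Conditions: H2 (1 atm), Pd/C, EtOAc, rt; filter; 2 M HCl, THF, 40 °C
Reagents that add atoms: water, O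
Why: Hydrogenation of a cis-disubstituted ring alkene creates no stereocentre and leaves the arene alone; aqueous acid then hydrolyses the dioxolane, and the ketone set free has no epimerisable neighbour.

Step 20
Reactants: 27 decalin-4-one
Product: 28 9α-(ArCH2)-5β,8β,9β-trimethyl-4-(trifluoromethanesulfonyloxy)-trans-octal-3-ene
Conditions: KN(SiMe3)2, THF, −78 °C; PhNTf2
Reagents that add atoms: N-phenylbis(trifluoromethanesulfonimide), O=S(=O)(N(c1ccccc1)S(=O)(=O)C(F)(F)F)C(F)(F)F
Why: Enol triflate formation; C-5 is quaternary, so the ketone can enolise only toward C-3 and one regioisomer is possible.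

Step 21
Reactants: 28 enol triflate; 4 (3-ethoxy-3-oxopropyl)zinc bromide
Product: 29 ethyl 3-[9α-(ArCH2)-5β,8β,9β-trimethyl-trans-octal-3-en-4-yl]propanoate
Conditions: PdCl2(dppf) (5 mol %), THF/NMP, 60 °C
Reagents that add atoms: none
Why: Negishi coupling of a hindered alkenyl triflate with a primary alkylzinc halide; the bidentate phosphine favours reductive elimination over β-hydride elimination, and the whole acid chain is attached in one step.

Step 22
Reactants: 29 alkene ester
Product: 31 ethyl 3-[3α-hydroxy-9α-(ArCH2)-5β,8β,9β-trimethyl-trans-decalin-4β-yl]propanoate (4α-H), via alkylborane 30 (not isolated)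
Conditions: 9-BBN, THF, 65 °C; then NaBO3·4H2O, H2O, rt
Reagents that add atoms: sodium perborate, [Na+].[O-]OB=O; 9-borabicyclo[3.3.1]nonane, B1C2CCCC1CCC2 (atoms kept only in 30)
Why: Hydroboration–oxidation; boron adds to the less substituted C-3 and hydrogen to C-4 in a syn addition from the α face, opposite the adjacent angular methyl, which sets C-4 with the chain β and equatorial. A dialkylborane is used because BH3 would leave B–H bonds that reduce the nearby ester through a cyclic transition state, and perborate oxidises the C–B bond with retention without hydrolysing the ester.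

Step 23
Reactants: 31 hydroxy ester
Product: 32 ethyl 3-[3-oxo-9α-(ArCH2)-5β,8β,9β-trimethyl-trans-decalin-4β-yl]propanoate
Conditions: Dess–Martin periodinane, NaHCO3, CH2Cl2, rt
Reagents that add atoms: none
Why: Neutral alcohol oxidation; C-4 is now α to a ketone, but the equatorial β chain is also the more stable arrangement, so enolisation would not change it.

Step 24
Reactants: 32 keto ester
Product: 33 ethyl 3-[3-(dibromomethylene)-9α-(ArCH2)-5β,8β,9β-trimethyl-trans-decalin-4β-yl]propanoate
Conditions: CBr4, PPh3, toluene, 80 °C
Reagents that add atoms: carbon tetrabromide, BrC(Br)(Br)Br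
Why: Ramirez dibromo-olefination; the ylide Ph3P=CBr2 formed in the flask is weakly basic, so the α-branched ketone should be olefinated without enolisation, and the exocyclic position of the new double bond is fixed by the mechanism.

Step 25
Reactants: 33 dibromoalkene
Product: 34 ethyl 3-[3-isopropylidene-9α-(ArCH2)-5β,8β,9β-trimethyl-trans-decalin-4β-yl]propanoate
Conditions: Me2Zn, Pd(P(t-Bu)3)2 (5 mol %), THF, 50 °C
Reagents that add atoms: dimethylzinc, C[Zn]C
Why: Twofold Negishi methylation of a 1,1-dibromoalkene; the bulky electron-rich phosphine allows oxidative addition to both hindered C–Br bonds, methyl has no β-hydrogen, and the ester is inert to the organozinc, so the isopropylidene forms without acid.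

Step 26
Reactants: 34 ethyl ester
Product: 35 3-[3-isopropylidene-9α-(ArCH2)-5β,8β,9β-trimethyl-trans-decalin-4β-yl]propanoic acid
Conditions: LiOH, THF/MeOH/H2O, rt; then 1 M HCl
Reagents that add atoms: lithium hydroxide, [Li+].[OH-]
Why: Saponification of an unhindered ester; it is done before the quinone exists, because quinones do not tolerate hydroxide.

Step 27
Reactants: 35 dimethyl ether acid
Product: 36 target
Conditions: (NH4)2Ce(NO3)6, MeCN/H2O, 0 °C
Reagents that add atoms: water, O
Why: Oxidative demethylation of a 1,4-dimethoxyarene by tetravalent cerium; two one-electron oxidations with addition of water at the methoxy-bearing carbons release methanol and give the quinone. The trialkylated dimethoxyarene is oxidised more easily than the tetrasubstituted alkene, so a short reaction at 0 °C should spare the isopropylidene.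

## Compound list

1 | 4-methoxy-2-methylphenol | COc1ccc(O)c(C)c1 | starting material
2 | 2-bromo-4-methoxy-6-methylphenol | COc1cc(C)c(O)c(Br)c1 | intermediate
3 | 1-bromo-2,5-dimethoxy-3-methylbenzene | COc1cc(C)c(OC)c(Br)c1 | intermediate
4 | (3-ethoxy-3-oxopropyl)zinc bromide | CCOC(=O)CC[Zn]Br | starting material
5 | ethyl 3-(2,5-dimethoxy-3-methylphenyl)propanoate | COc1cc(C)c(OC)c(CCC(=O)OCC)c1 | intermediate
6 | 3-(2,5-dimethoxy-3-methylphenyl)-N-methoxy-N-methylpropanamide (Weinreb amide, not isolated) | COc1cc(C)c(OC)c(CCC(=O)N(C)OC)c1 | intermediate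
7 | 5-(2,5-dimethoxy-3-methylphenyl)pent-1-en-3-one | COc1cc(C)c(OC)c(CCC(=O)C=C)c1 | intermediate
8 | 2-methylcyclohexane-1,3-dione | CC1C(=O)CCCC1=O | starting material
9 | 2-[5-(2,5-dimethoxy-3-methylphenyl)-3-oxopentyl]-2-methylcyclohexane-1,3-dione | COc1cc(C)c(OC)c(CCC(=O)CCC2(C)C(=O)CCCC2=O)c1 | intermediate
10 | (5R)-9-(ArCH2)-5-methyl-Δ9(10)-octalin-4,8-dione [(8aR)-5-(ArCH2)-8a-methyl-3,4,8,8a-tetrahydronaphthalene-1,6(2H,7H)-dione] | COc1cc(C)c(OC)c(CC2=C3CCCC(=O)[C@]3(C)CCC2=O)c1 | intermediate
11 | (5R)-4,4-ethylenedioxy-9-(ArCH2)-5-methyl-Δ9(10)-octalin-8-one | COc1cc(C)c(OC)c(CC2=C3CCCC4(OCCO4)[C@]3(C)CCC2=O)c1 | intermediate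
12 | 8-(tert-butyldimethylsilyloxy)-4,4-ethylenedioxy-9-(ArCH2)-5β-methyl-octalin-1(10),8-diene (silyl dienol ether, not isolated) | COc1cc(C)c(OC)c(CC2=C(O[Si](C)(C)C(C)(C)C)CC[C@]3(C)C2=CCCC34OCCO4)c1 | intermediate
13 | 4,4-ethylenedioxy-1β-hydroxy-9-(ArCH2)-5β-methyl-Δ9(10)-octalin-8-one | COc1cc(C)c(OC)c(CC2=C3[C@@H](O)CCC4(OCCO4)[C@]3(C)CCC2=O)c1 | intermediate
14 | 4,4-ethylenedioxy-1β-(triethylsilyloxy)-9-(ArCH2)-5β-methyl-Δ9(10)-octalin-8-one | COc1cc(C)c(OC)c(CC2=C3[C@@H](O[Si](CC)(CC)CC)CCC4(OCCO4)[C@]3(C)CCC2=O)c1 | intermediate
15 | 4,4-ethylenedioxy-1β-(triethylsilyloxy)-9-(ArCH2)-5β-methyl-8-(trifluoromethanesulfonyloxy)-octalin-7,9(10)-diene | COc1cc(C)c(OC)c(CC2=C3[C@@H](O[Si](CC)(CC)CC)CCC4(OCCO4)[C@]3(C)CC=C2OS(=O)(=O)C(F)(F)F)c1 | intermediate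
16 | 4,4-ethylenedioxy-1β-(triethylsilyloxy)-9-(ArCH2)-5β,8-dimethyl-octalin-7,9(10)-diene | COc1cc(C)c(OC)c(CC2=C3[C@@H](O[Si](CC)(CC)CC)CCC4(OCCO4)[C@]3(C)CC=C2C)c1 | intermediate
17 | 4,4-ethylenedioxy-1β-(triethylsilyloxy)-9-(ArCH2)-5β,8β-dimethyl-Δ9(10)-octalin | COc1cc(C)c(OC)c(CC2=C3[C@@H](O[Si](CC)(CC)CC)CCC4(OCCO4)[C@]3(C)CC[C@H]2C)c1 | intermediate
18 | 4,4-ethylenedioxy-9-(ArCH2)-5β,8β-dimethyl-Δ9(10)-octalin-1β-ol (precursor of the key step) | COc1cc(C)c(OC)c(CC2=C3[C@@H](O)CCC4(OCCO4)[C@]3(C)CC[C@H]2C)c1 | intermediate
19 | ethylzinc alkoxide of 18 (not isolated) | COc1cc(C)c(OC)c(CC2=C3[C@@H](O[Zn]CC)CCC4(OCCO4)[C@]3(C)CC[C@H]2C)c1 | intermediate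
20 | 4,4-ethylenedioxy-9α-(ArCH2)-5β,8β-dimethyl-9β,10β-methanodecalin-1β-ol (product of the key step) | COc1cc(C)c(OC)c(C[C@]23C[C@]24[C@@H](O)CCC5(OCCO5)[C@]4(C)CC[C@H]3C)c1 | intermediate
21 | 4,4-ethylenedioxy-9α-(ArCH2)-5β,8β-dimethyl-9β,10β-methanodecalin-1-one | COc1cc(C)c(OC)c(C[C@]23C[C@]24C(=O)CCC5(OCCO5)[C@]4(C)CC[C@H]3C)c1 | intermediate
22 | lithium 4,4-ethylenedioxy-9α-(ArCH2)-5β,8β,9β-trimethyl-octal-1(10)-en-1-olate (not isolated) | COc1cc(C)c(OC)c(C[C@]2(C)C3=C(O[Li])CCC4(OCCO4)[C@]3(C)CC[C@H]2C)c1 | intermediate
23 | 4,4-ethylenedioxy-9α-(ArCH2)-5β,8β,9β-trimethyl-trans-decalin-1-one (10α-H) | COc1cc(C)c(OC)c(C[C@]2(C)[C@H]3C(=O)CCC4(OCCO4)[C@]3(C)CC[C@H]2C)c1 | intermediate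
24 | 4,4-ethylenedioxy-9α-(ArCH2)-5β,8β,9β-trimethyl-1-(trifluoromethanesulfonyloxy)-trans-octal-1-ene | COc1cc(C)c(OC)c(C[C@]2(C)[C@H]3C(OS(=O)(=O)C(F)(F)F)=CCC4(OCCO4)[C@]3(C)CC[C@H]2C)c1 | intermediate
25 | 4,4-ethylenedioxy-9α-(ArCH2)-5β,8β,9β-trimethyl-trans-octal-1-ene | COc1cc(C)c(OC)c(C[C@]2(C)[C@H]3C=CCC4(OCCO4)[C@]3(C)CC[C@H]2C)c1 | intermediate
26 | 4,4-ethylenedioxy-9α-(ArCH2)-5β,8β,9β-trimethyl-trans-decalin (not isolated) | COc1cc(C)c(OC)c(C[C@]2(C)[C@H]3CCCC4(OCCO4)[C@]3(C)CC[C@H]2C)c1 | intermediate
27 | 9α-(ArCH2)-5β,8β,9β-trimethyl-trans-decalin-4-one | COc1cc(C)c(OC)c(C[C@]2(C)[C@H]3CCCC(=O)[C@]3(C)CC[C@H]2C)c1 | intermediate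
28 | 9α-(ArCH2)-5β,8β,9β-trimethyl-4-(trifluoromethanesulfonyloxy)-trans-octal-3-ene | COc1cc(C)c(OC)c(C[C@]2(C)[C@H]3CCC=C(OS(=O)(=O)C(F)(F)F)[C@]3(C)CC[C@H]2C)c1 | intermediate
29 | ethyl 3-[9α-(ArCH2)-5β,8β,9β-trimethyl-trans-octal-3-en-4-yl]propanoate | COc1cc(C)c(OC)c(C[C@]2(C)[C@H]3CCC=C(CCC(=O)OCC)[C@]3(C)CC[C@H]2C)c1 | intermediate
30 | 3α-(9-borabicyclo[3.3.1]nonan-9-yl) adduct of 29 (4α-H, 4β-chain; not isolated) | COc1cc(C)c(OC)c(C[C@]2(C)[C@H]3CC[C@H](B4C5CCCC4CCC5)[C@@H](CCC(=O)OCC)[C@]3(C)CC[C@H]2C)c1 | intermediate
31 | ethyl 3-[3α-hydroxy-9α-(ArCH2)-5β,8β,9β-trimethyl-trans-decalin-4β-yl]propanoate | COc1cc(C)c(OC)c(C[C@]2(C)[C@H]3CC[C@H](O)[C@@H](CCC(=O)OCC)[C@]3(C)CC[C@H]2C)c1 | intermediate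
32 | ethyl 3-[3-oxo-9α-(ArCH2)-5β,8β,9β-trimethyl-trans-decalin-4β-yl]propanoate | COc1cc(C)c(OC)c(C[C@]2(C)[C@H]3CCC(=O)[C@@H](CCC(=O)OCC)[C@]3(C)CC[C@H]2C)c1 | intermediate
33 | ethyl 3-[3-(dibromomethylene)-9α-(ArCH2)-5β,8β,9β-trimethyl-trans-decalin-4β-yl]propanoate | COc1cc(C)c(OC)c(C[C@]2(C)[C@H]3CCC(=C(Br)Br)[C@@H](CCC(=O)OCC)[C@]3(C)CC[C@H]2C)c1 | intermediate
34 | ethyl 3-[3-isopropylidene-9α-(ArCH2)-5β,8β,9β-trimethyl-trans-decalin-4β-yl]propanoate | COc1cc(C)c(OC)c(C[C@]2(C)[C@H]3CCC(=C(C)C)[C@@H](CCC(=O)OCC)[C@]3(C)CC[C@H]2C)c1 | intermediate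
35 | 3-[3-isopropylidene-9α-(ArCH2)-5β,8β,9β-trimethyl-trans-decalin-4β-yl]propanoic acid | COc1cc(C)c(OC)c(C[C@]2(C)[C@H]3CCC(=C(C)C)[C@@H](CCC(=O)O)[C@]3(C)CC[C@H]2C)c1 | intermediate
36 | target | CC1=CC(=O)C=C(C[C@]2(C)[C@H]3CCC(=C(C)C)[C@@H](CCC(=O)O)[C@]3(C)CC[C@H]2C)C1=O | target

## Step count and least certain steps

Total: 27 steps. Longest linear sequence: 27 steps (1 to 36); 4 and 8 are bought.

**Step 14 (key step).** The most likely failure is slow methylene transfer. The alkene is tetrasubstituted and lies between a quaternary carbon and a carbon bearing the arylmethyl group, so O-methylation of the zinc alkoxide, or recovery of 18, could win over cyclopropanation. Facial control is the lesser worry, since the α face has no directing group.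
Fallback: a [2,3]-Wittig–Still rearrangement, which uses the same hydroxyl to deliver one carbon to the β face of C-9 but forms no three-membered ring. It sets out from 18. Alkylation with KH and Bu3SnCH2I should give the (tributylstannyl)methyl ether F1. Tin–lithium exchange with n-BuLi at −78 °C triggers the suprafacial shift to the 9β-hydroxymethyl Δ1(10)-octalin F2. Oxidation with Dess–Martin periodinane gives the aldehyde F3, which has no α-hydrogen. Wolff–Kishner reduction (N2H4, KOH, diethylene glycol) gives the 9β-methyl Δ1(10)-octalin F4. Hydrogenation over Pd/C from the α face, the β face being closed by the C-5 and C-9 methyls, returns to the route at 26.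

**Step 16.** The concern is which cyclopropane bond breaks. Both the C-10–CH2 bond and the C-10–C-9 bond are conjugated with the carbonyl. In the chair form of ring A it is the C-10–C-9 bond that is aligned with the carbonyl π system, and its cleavage would enlarge ring B to a seven-membered ring. That chair should be disfavoured, because it places C-9 syn-axial to the axial ketal oxygen on C-4, and the twist form aligns the CH2 bond. Dissolving-metal conditions add an electronic preference for the primary carbon, which is why Li/NH3 is proposed rather than SmI2, but a mixture cannot be excluded. Lesser risks are partial reduction of the aryl ring and loss of the trans fusion if the enolate equilibrates.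
Fallback: an Eschenmoser–Claisen rearrangement, which needs no cyclopropane. It sets out from 18. Heating with N,N-dimethylacetamide dimethyl acetal in xylene should transfer a CH2CONMe2 group from the C-1 oxygen to the β face of C-9 and give the unsaturated amide F5. Hydrogenation over Pd/C from the α face gives the trans-fused amide F6. Cp2Zr(H)Cl reduces it to the aldehyde F7. Decarbonylation with stoichiometric RhCl(PPh3)3 in hot toluene leaves the methyl group and returns to the route at 26.

**Step 12.** What may go wrong is loss of chemoselectivity or position: 1,4-addition of hydrogen across the diene, migration of the tetrasubstituted double bond, or shielding of the α face by the aryl ring, which can fold under C-8.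
Fallback: hydroboration and deoxygenation, set out from 16. BH3·SMe2 then NaOH/H2O2 should add boron to C-7 and hydrogen to C-8 from the α face, under the same control by the angular methyl, to give the 7α-alcohol F8. NaH, CS2 and MeI give the xanthate F9. Barton–McCombie reduction with Bu3SnH and AIBN at high stannane concentration removes the oxygen and returns to the route at 17.

**Step 6.** Enamine formation next to the bulky arylethyl chain may be slow, and the enantioselectivity may fall short of what the methyl-substituted analogue allows.
Fallback: resolution in place of asymmetric induction, set out from 9. Cyclisation with pyrrolidine and acetic acid gives racemic 10, which is ketalised as in step 7; the enantiomers of 11 are then separated on a chiral stationary phase, or 10 is enriched by recrystallisation, and the route is rejoined at 11.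

**Step 22.** 9-BBN may add too slowly to a trisubstituted alkene next to a quaternary carbon, and forcing the reaction invites partial reduction of the ester.
Fallback: let the borane reduce the ester and restore the oxidation level afterwards, set out from 29. Excess BH3·SMe2 then NaOH/H2O2 gives the diol F10 with the same configuration at C-3 and C-4. TEMPO (cat.) with PhI(OAc)2 in MeCN/H2O oxidises both alcohols to the keto acid F11. EtI and K2CO3 in DMF return to the route at 32.

**Step 24.** Olefination may stall at a ketone flanked by the equatorial chain, because the product builds up allylic 1,3-strain between a bromine and that chain.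
Fallback: a reductive carbonyl coupling, set out from 32. McMurry cross-coupling with an excess of acetone (TiCl4, Zn, pyridine, THF, reflux) should give the isopropylidene compound directly; the volatile acetone dimer is removed and the route is rejoined at 34.

## Further compounds

F1 | step 14 | (tributylstannyl)methyl ether of 18 | COc1cc(C)c(OC)c(CC2=C3[C@@H](OC[Sn](CCCC)(CCCC)CCCC)CCC4(OCCO4)[C@]3(C)CC[C@H]2C)c1
F2 | step 14 | 4,4-ethylenedioxy-9β-(hydroxymethyl)-9α-(ArCH2)-5β,8β-dimethyl-octal-1(10)-ene | COc1cc(C)c(OC)c(C[C@]2(CO)C3=CCCC4(OCCO4)[C@]3(C)CC[C@H]2C)c1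
F3 | step 14 | 4,4-ethylenedioxy-9β-formyl-9α-(ArCH2)-5β,8β-dimethyl-octal-1(10)-ene | COc1cc(C)c(OC)c(C[C@]2(C=O)C3=CCCC4(OCCO4)[C@]3(C)CC[C@H]2C)c1
F4 | step 14 | 4,4-ethylenedioxy-9α-(ArCH2)-5β,8β,9β-trimethyl-octal-1(10)-ene | COc1cc(C)c(OC)c(C[C@]2(C)C3=CCCC4(OCCO4)[C@]3(C)CC[C@H]2C)c1
F5 | step 16 | 2-[4,4-ethylenedioxy-9α-(ArCH2)-5β,8β-dimethyl-octal-1(10)-en-9β-yl]-N,N-dimethylacetamide | COc1cc(C)c(OC)c(C[C@]2(CC(=O)N(C)C)C3=CCCC4(OCCO4)[C@]3(C)CC[C@H]2C)c1
F6 | step 16 | 2-[4,4-ethylenedioxy-9α-(ArCH2)-5β,8β-dimethyl-trans-decalin-9β-yl]-N,N-dimethylacetamide | COc1cc(C)c(OC)c(C[C@]2(CC(=O)N(C)C)[C@H]3CCCC4(OCCO4)[C@]3(C)CC[C@H]2C)c1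
F7 | step 16 | 2-[4,4-ethylenedioxy-9α-(ArCH2)-5β,8β-dimethyl-trans-decalin-9β-yl]acetaldehyde | COc1cc(C)c(OC)c(C[C@]2(CC=O)[C@H]3CCCC4(OCCO4)[C@]3(C)CC[C@H]2C)c1
F8 | step 12 | 4,4-ethylenedioxy-1β-(triethylsilyloxy)-9-(ArCH2)-5β,8β-dimethyl-Δ9(10)-octalin-7α-ol | COc1cc(C)c(OC)c(CC2=C3[C@@H](O[Si](CC)(CC)CC)CCC4(OCCO4)[C@]3(C)C[C@H](O)[C@H]2C)c1
F9 | step 12 | S-methyl xanthate of F8 | COc1cc(C)c(OC)c(CC2=C3[C@@H](O[Si](CC)(CC)CC)CCC4(OCCO4)[C@]3(C)C[C@H](OC(=S)SC)[C@H]2C)c1
F0 | step 6 | none | none
F10 | step 22 | 4β-(3-hydroxypropyl)-9α-(ArCH2)-5β,8β,9β-trimethyl-trans-decalin-3α-ol | COc1cc(C)c(OC)c(C[C@]2(C)[C@H]3CC[C@H](O)[C@@H](CCCO)[C@]3(C)CC[C@H]2C)c1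
F11 | step 22 | 3-[3-oxo-9α-(ArCH2)-5β,8β,9β-trimethyl-trans-decalin-4β-yl]propanoic acid | COc1cc(C)c(OC)c(C[C@]2(C)[C@H]3CCC(=O)[C@@H](CCC(=O)O)[C@]3(C)CC[C@H]2C)c1
F0 | step 24 | none | none
A1 | alternative 1 | methyl ester of the 4-methoxy-2-methyl-6-(decalinylmethyl)phenol (benzannulation product) | COc1cc(C)c(O)c(C[C@]2(C)[C@H]3CCC(=C(C)C)[C@@H](CCC(=O)OC)[C@]3(C)CC[C@H]2C)c1
A2 | alternative 1 | methyl 3-[3-isopropylidene-5β,8β,9β-trimethyl-9α-(prop-2-ynyl)-trans-decalin-4β-yl]propanoate (alkyne partner) | C#CC[C@]1(C)[C@H]2CCC(=C(C)C)[C@@H](CCC(=O)OC)[C@]2(C)CC[C@H]1C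
A3 | alternative 1 | pentacarbonyl[(E)-1-methoxybut-2-enylidene]chromium | COC(=[Cr])/C=C/C.[C-]#[O+].[C-]#[O+].[C-]#[O+].[C-]#[O+].[C-]#[O+]
A4 | alternative 2 | trans-fused octalin aldehyde with isopropylidene (cycloadduct) | COc1cc(C)c(OC)c(C[C@]2(C)[C@H]3C=CC(=C(C)C)[C@@H](C=O)[C@]3(C)CC[C@H]2C)c1
A5 | alternative 2 | (2E,8E)-7-(ArCH2)-3,6,7,12-tetramethyltrideca-2,8,10,11-tetraenal (vinylallene enal) | O=C/C=C(\C)CC[C@@H](C)[C@](C)(Cc1cc(OC)cc(C)c1OC)/C=C/C=C=C(C)C
A6 | alternative 3 | trans-decalin hydroxy ketone (bicyclisation product) | COc1cc(C)c(OC)c(C[C@]2(C)[C@H]3CCC(=O)[C@@H](CCC(=O)OC)[C@]3(C)CC[C@H]2O)c1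
A7 | alternative 3 | epoxy diene (Z)-silyl enol ether (cyclisation substrate) | COC(=O)CC/C=C(O[Si](C)(C)C(C)(C)C)/CC/C=C(\C)CC[C@H]1O[C@]1(C)Cc2cc(OC)cc(C)c2OC
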